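Minutes are the unit of this flask; its charge, steps and questions come first.

free monomer 1.0 M; pre-initiator 5.0 mM; time 50 min

    free monomer + initiator → living end + monomer in chains (k1 = 5.0 × 10⁻⁴ /M/s)
    free monomer + living end → monomer in chains + living end, rate k2*[living end]*[free monomer] (k2 = 0.35 /M/s)
    pre-initiator ⇌ initiator (K3 = 0.84, k3 = 0.0014 /s)

- average number of monomer units in a chain (chains begun, living or dead) at 50 min
- part of the free monomer that has reacted at 50 min

How quickly do pre-initiator and initiator balance? Their relaxation half-life is 3.77 min, far shorter than the 50 min run, so I treat them as a pre-equilibrium.

What share of that pool is initiator? It is 45.7 %, which gives 2.28 mM from the charge.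

Does the pool drain? Yes: initiator has a half-life of 23 min by the first step, so the pool's half-life at charged monomer is 50.6 min, about the length of the run.

What ties chain length to conversion? Chains begin at the first constant times initiator times free monomer, and monomer enters chains at the second constant times living end times free monomer. Free monomer cancels in the ratio. With initiator steady, chain length is the square root of second constant × monomer reacted / (2 × first constant × initiator). With all charged monomer reacted and initiator at 2.28 mM, this gives the chain yardstick 392.

But this flask has neither condition, has it? No: by this rule, chains shorten with incomplete conversion and lengthen as the pool shrinks. I commit to about 392 for the chain length. The rule has no clock, so my reckoning gives no conversion.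

The forecast gives 365 (330 to 400) and 62 % (56 % to 68 %), with “about 1.7 mM of chains have begun by 50 min”. My figure is higher than its chain length.

The flask gives a chain length of 371 and a conversion of 62.7 %, both within the forecast's ranges, and 37 % of the charged free monomer is still there at 50.0 min. Scaling the yardstick by the square root of conversion times 2.28 mM over the initiator at 50.0 min, 0.00145 M, gives 389 for this flask. The neighbour charged with 0.0085 M of pre-initiator reached 78.8 % with 0.00266 M of initiator at 50.0 min, so the same yardstick gives 322. That neighbour's simulated chain length is 314.

(The numbers of this flask are those of an exercise; the rest is arithmetic.)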